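The isoflavanone is traced back to the corresponding 3-aryl-2H-chromene, in which C3 and C4 are still alkene carbons, and this chromene is disconnected at C3–C4 and O1–C2. The disconnection rests on the fact that C4 and O1 sit on neighbouring carbons of ring A (C4a and C8a): with C4 read as a formyl group, ring A is an ortho-hydroxybenzaldehyde that lacks only C3 (bearing ring B) and the C2 methylene. One operation joins an alkenylboronic acid carrying exactly these two carbons and closes ring C. The partners are bis-MOM phloroglucinaldehyde and a 1-arylvinylboronic acid whose bromine stands in for the prenyl group; C3 is set afterwards by hydroboration.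

Key step: step 7

Assumption: the target's only stereocentre, C3, is S. The facial preference of isopinocampheylborane on the isoflavene is taken from its behaviour towards 1-arylcycloalkenes; if the opposite sense is found, the reagent from (−)-α-pinene is used and nothing else changes.

Step 1
Reactants: 1 2,4,6-trihydroxybenzaldehyde
Product: 2 2-hydroxy-4,6-bis(methoxymethoxy)benzaldehyde
Conditions: MOMCl (2.1 equiv), i-Pr2NEt, CH2Cl2, 0 °C
Reagents that add atoms: chloromethyl methyl ether (MOMCl), COCCl
Why: MOM ether formation (Williamson-type O-alkylation) should stop after two groups because the last ortho-hydroxyl is locked in a hydrogen bond to the formyl oxygen and is the least nucleophilic of the three.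

Step 2
Reactants: 3 4-hydroxy-2-methoxybenzaldehyde
Product: 4 5-bromo-4-hydroxy-2-methoxybenzaldehyde
Conditions: NBS (1.0 equiv), MeCN, 0 °C
Reagents that add atoms: N-bromosuccinimide, O=C1CCC(=O)N1Br
Why: Electrophilic aromatic bromination should go to C5, which is ortho to the free phenol and para to the methoxy group, whereas C3 is flanked by two oxygen substituents and C6 is not activated.

Step 3
Reactants: 4 5-bromo-4-hydroxy-2-methoxybenzaldehyde
Product: 5 5-bromo-2-methoxy-4-(methoxymethoxy)benzaldehyde
Conditions: MOMCl, i-Pr2NEt, CH2Cl2, 0 °C → rt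
Reagents that add atoms: chloromethyl methyl ether (MOMCl), COCCl
Why: MOM ether formation on the single, acidic phenol (Williamson-type O-alkylation) gives a group that tolerates every basic, reductive and oxidative step up to the last one.

Step 4
Reactants: 5 5-bromo-2-methoxy-4-(methoxymethoxy)benzaldehyde
Product: 6 1-bromo-5-ethynyl-4-methoxy-2-(methoxymethoxy)benzene
Conditions: Ohira–Bestmann reagent, K2CO3, MeOH, rt
Reagents that add atoms: dimethyl (1-diazo-2-oxopropyl)phosphonate, COP(=O)(OC)C(=[N+]=[N-])C(C)=O
Why: Seyferth–Gilbert homologation in its Ohira–Bestmann form turns an aryl aldehyde into the terminal alkyne under carbonate conditions that leave the aryl bromide and the MOM ether untouched.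

Step 5
Reactants: 6 1-bromo-5-ethynyl-4-methoxy-2-(methoxymethoxy)benzene
Product: 7 2-{1-[5-bromo-2-methoxy-4-(methoxymethoxy)phenyl]ethenyl}-4,4,5,5-tetramethyl-1,3,2-dioxaborolane
Conditions: B2pin2 (1.1 equiv), MeOH (2 equiv), (SIMes)CuCl (5 mol %; SIMes = 1,3-dimesitylimidazolidin-2-ylidene), NaOt-Bu (5 mol %), THF, −15 °C
Reagents that add atoms: bis(pinacolato)diboron, CC1(C)OB(OC1(C)C)B1OC(C)(C)C(C)(C)O1
Why: NHC–copper-catalysed protoboration (syn addition of a copper–boryl bond across the alkyne, then protonation of the alkenylcopper by MeOH) places boron on the internal carbon of aryl acetylenes when the carbene carries N-aryl groups, monovalent copper leaves the aryl bromide alone at this temperature, and any linear isomer is removed by chromatography.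

Step 6
Reactants: 7 2-{1-[5-bromo-2-methoxy-4-(methoxymethoxy)phenyl]ethenyl}-4,4,5,5-tetramethyl-1,3,2-dioxaborolane
Product: 8 {1-[5-bromo-2-methoxy-4-(methoxymethoxy)phenyl]ethenyl}boronic acid
Conditions: NaIO4, NH4OAc, acetone/H2O, rt; used without storage
Reagents that add atoms: water, O
Why: Periodate deprotection of a pinacol boronate works by oxidative cleavage of the pinacol released in the hydrolysis equilibrium, which drives the ester to the free boronic acid at near-neutral pH and so spares the MOM ether and the alkene.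

Step 7
Reactants: 2 2-hydroxy-4,6-bis(methoxymethoxy)benzaldehyde; 8 {1-[5-bromo-2-methoxy-4-(methoxymethoxy)phenyl]ethenyl}boronic acid
Product: 11 3-[5-bromo-2-methoxy-4-(methoxymethoxy)phenyl]-5,7-bis(methoxymethoxy)-2H-chromene, via aminophenol adduct 9 (not isolated), via ortho-quinone methide 10 (not isolated)
Conditions: Bn2NH (1.0 equiv, regenerated), 1,4-dioxane, 50 → 90 °C
Reagents that add atoms: none
Why: The secondary amine condenses with the formyl group of 2 to an iminium ion while the neighbouring phenoxide binds the boronic acid as a tetracoordinate boronate, from which the alkenyl carbon that carries boron and ring B is delivered intramolecularly to the iminium carbon, forming C3–C4 in adduct 9 (Petasis borono-Mannich reaction). On heating, the electron-rich ring A expels the amine to give ortho-quinone methide 10, a 1-oxatriene that closes ring C by a thermal disrotatory oxa-6π electrocyclisation, which forms O1–C2 and restores the aromaticity of ring A. The closest known reaction type is the amine-mediated condensation of salicylaldehydes with alkenylboronic acids to 2H-chromenes. No stereocentre is created, since C3 and C4 emerge as the alkene that is hydroborated in step 8. The step needs regioselectivity (aryl at C3, not C2) and selectivity for one phenol: the first follows because only the boron-bound carbon is transferred, the second because only the free 2-hydroxyl beside the aldehyde can form the boronate and later the quinone methide, the other two oxygens being capped as MOM ethers. Amine addition to 10 is reversible, so both geometries of its exocyclic alkene should funnel into the cyclisable one, and the aryl bromide and MOM ethers are inert to amine and boronic acid at this temperature.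

Step 8
Reactants: 11 3-[5-bromo-2-methoxy-4-(methoxymethoxy)phenyl]-5,7-bis(methoxymethoxy)-2H-chromene
Product: 13 (3S,4R)-3-[5-bromo-2-methoxy-4-(methoxymethoxy)phenyl]-5,7-bis(methoxymethoxy)chroman-4-ol, via alkyl(isopinocampheyl)borane 12 (not isolated)
Conditions: (IpcBH2)2·TMEDA [from (+)-α-pinene], BF3·OEt2, THF, filter; filtrate + 11, −25 → 0 °C; then NaOH, H2O2, 0 °C → rt
Reagents that add atoms: hydrogen peroxide, OO
Why: Asymmetric hydroboration–oxidation adds B–H syn with boron at the unsubstituted C4 and hydrogen at the aryl-bearing C3, stereoretentive C–B oxidation then gives the trans alcohol, and the isopinocampheyl group should select the alkene face as it does for 1-arylcycloalkenes, which sets C3 as S and C4 as R.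

Step 9
Reactants: 13 (3S,4R)-3-[5-bromo-2-methoxy-4-(methoxymethoxy)phenyl]-5,7-bis(methoxymethoxy)chroman-4-ol; 14 4,4,5,5-tetramethyl-2-(3-methylbut-2-en-1-yl)-1,3,2-dioxaborolane (prenylboronic acid pinacol ester)
Product: 15 (3S,4R)-3-[2-methoxy-4-(methoxymethoxy)-5-(3-methylbut-2-en-1-yl)phenyl]-5,7-bis(methoxymethoxy)chroman-4-ol
Conditions: 14 (1.5 equiv), PdCl2(IPent)(3-chloropyridine) (3 mol %; IPent = 1,3-bis[2,6-di(pentan-3-yl)phenyl]imidazol-2-ylidene), KOH (5 M aq), THF, 70 °C
Reagents that add atoms: none
Why: Suzuki–Miyaura coupling of an allylic boronate, in which the very bulky carbene on the zerovalent palladium generated from the divalent precatalyst favours C–C bond formation at the unsubstituted allyl terminus and so gives the linear prenyl arene, is run here because C3 is not yet next to a carbonyl and therefore tolerates the strong base.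

Step 10
Reactants: 15 (3S,4R)-3-[2-methoxy-4-(methoxymethoxy)-5-(3-methylbut-2-en-1-yl)phenyl]-5,7-bis(methoxymethoxy)chroman-4-ol
Product: 16 (3S)-3-[2-methoxy-4-(methoxymethoxy)-5-(3-methylbut-2-en-1-yl)phenyl]-5,7-bis(methoxymethoxy)chroman-4-one
Conditions: Dess–Martin periodinane, NaHCO3, CH2Cl2, 0 °C → rt
Reagents that add atoms: none
Why: Dess–Martin oxidation of the benzylic secondary alcohol runs under buffered, essentially neutral conditions, so the now enolisable C3 centre, the prenyl alkene and the MOM ethers should survive while the C4 stereocentre is removed as intended.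

Step 11
Reactants: 16 (3S)-3-[2-methoxy-4-(methoxymethoxy)-5-(3-methylbut-2-en-1-yl)phenyl]-5,7-bis(methoxymethoxy)chroman-4-one
Product: 17 (3S)-5,7-dihydroxy-3-[4-hydroxy-2-methoxy-5-(3-methylbut-2-en-1-yl)phenyl]chroman-4-one (target)
Conditions: HCl (1.25 M in MeOH), 0 °C → rt, monitored; quench into pH 6 phosphate buffer
Reagents that add atoms: none
Why: Acid-catalysed acetal exchange with methanol (MOM ether cleavage) frees the three phenols, and low temperature, short exposure and a work-up that never turns basic are chosen because enolisation at C3 and addition of the neighbouring phenol to the prenyl alkene should both be slow under such conditions.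

Compound list
1 | 2,4,6-trihydroxybenzaldehyde | O=Cc1c(O)cc(O)cc1O | starting material
2 | 2-hydroxy-4,6-bis(methoxymethoxy)benzaldehyde | O=Cc1c(O)cc(OCOC)cc1OCOC | intermediate
3 | 4-hydroxy-2-methoxybenzaldehyde | COc1cc(O)ccc1C=O | starting material
4 | 5-bromo-4-hydroxy-2-methoxybenzaldehyde | COc1cc(O)c(Br)cc1C=O | intermediate
5 | 5-bromo-2-methoxy-4-(methoxymethoxy)benzaldehyde | COc1cc(OCOC)c(Br)cc1C=O | intermediate
6 | 1-bromo-5-ethynyl-4-methoxy-2-(methoxymethoxy)benzene | C#Cc1cc(Br)c(OCOC)cc1OC | intermediate
7 | 2-{1-[5-bromo-2-methoxy-4-(methoxymethoxy)phenyl]ethenyl}-4,4,5,5-tetramethyl-1,3,2-dioxaborolane | C=C(B1OC(C)(C)C(C)(C)O1)c1cc(Br)c(OCOC)cc1OC | intermediate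
8 | {1-[5-bromo-2-methoxy-4-(methoxymethoxy)phenyl]ethenyl}boronic acid | C=C(B(O)O)c1cc(Br)c(OCOC)cc1OC | intermediate
9 | 2-{2-[5-bromo-2-methoxy-4-(methoxymethoxy)phenyl]-1-(dibenzylamino)prop-2-en-1-yl}-3,5-bis(methoxymethoxy)phenol (racemic at the amine-bearing carbon) | C=C(c1cc(Br)c(OCOC)cc1OC)C(N(Cc1ccccc1)Cc1ccccc1)c1c(O)cc(OCOC)cc1OCOC | intermediate (not isolated)
10 | (6Z)-6-{2-[5-bromo-2-methoxy-4-(methoxymethoxy)phenyl]prop-2-en-1-ylidene}-3,5-bis(methoxymethoxy)cyclohexa-2,4-dien-1-one | C=C(c1cc(Br)c(OCOC)cc1OC)/C=C1\C(=O)C=C(OCOC)C=C1OCOC | intermediate (not isolated)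
11 | 3-[5-bromo-2-methoxy-4-(methoxymethoxy)phenyl]-5,7-bis(methoxymethoxy)-2H-chromene | COc1cc(OCOC)c(Br)cc1C1=Cc2c(OCOC)cc(OCOC)cc2OC1 | intermediate
12 | {(3S,4R)-3-[5-bromo-2-methoxy-4-(methoxymethoxy)phenyl]-5,7-bis(methoxymethoxy)chroman-4-yl}[(1R,2S,3R,5R)-isopinocampheyl]borane | COc1cc(OCOC)c(Br)cc1[C@H]1COc2cc(OCOC)cc(OCOC)c2[C@@H]1B[C@@H]1C[C@@H]2C[C@H]([C@H]1C)C2(C)C | intermediate (not isolated)
13 | (3S,4R)-3-[5-bromo-2-methoxy-4-(methoxymethoxy)phenyl]-5,7-bis(methoxymethoxy)chroman-4-ol (3-aryl and 4-OH trans) | COc1cc(OCOC)c(Br)cc1[C@H]1COc2cc(OCOC)cc(OCOC)c2[C@@H]1O | intermediate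
14 | 4,4,5,5-tetramethyl-2-(3-methylbut-2-en-1-yl)-1,3,2-dioxaborolane | CC(C)=CCB1OC(C)(C)C(C)(C)O1 | starting material
15 | (3S,4R)-3-[2-methoxy-4-(methoxymethoxy)-5-(3-methylbut-2-en-1-yl)phenyl]-5,7-bis(methoxymethoxy)chroman-4-ol | COc1cc(OCOC)c(CC=C(C)C)cc1[C@H]1COc2cc(OCOC)cc(OCOC)c2[C@@H]1O | intermediate
16 | (3S)-3-[2-methoxy-4-(methoxymethoxy)-5-(3-methylbut-2-en-1-yl)phenyl]-5,7-bis(methoxymethoxy)chroman-4-one | COc1cc(OCOC)c(CC=C(C)C)cc1[C@H]1COc2cc(OCOC)cc(OCOC)c2C1=O | intermediate
17 | (3S)-5,7-dihydroxy-3-[4-hydroxy-2-methoxy-5-(3-methylbut-2-en-1-yl)phenyl]chroman-4-one | COc1cc(O)c(CC=C(C)C)cc1[C@H]1COc2cc(O)cc(O)c2C1=O | target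

Total step count: 11 (step 1 for the ring A aldehyde, steps 2–6 for the ring B boronic acid, steps 7–11 after their union).
Longest linear sequence: 10 steps (3 → 4 → 5 → 6 → 7 → 8 → 11 → 13 → 15 → 16 → 17).

Steps most likely to fail

Step 7. Iminium formation at the doubly ortho-substituted, electron-rich formyl group may be slow, so that protodeboronation or oligomerisation of the arylvinylboronic acid outruns alkenyl transfer. The fallback sets out from 7 and 2 and returns at 11; it replaces boron-to-carbon transfer by a polar carbonyl addition. Iododeboronation of 7 (NaOMe, then I2, THF, −78 → 0 °C) would give 1-bromo-5-(1-iodoethenyl)-4-methoxy-2-(methoxymethoxy)benzene F1. Iodine–magnesium exchange with i-PrMgCl·LiCl at −40 °C, expected to be faster at the alkenyl iodide than at the electron-rich aryl bromide, would give {1-[5-bromo-2-methoxy-4-(methoxymethoxy)phenyl]ethenyl}magnesium chloride F2. Grignard addition of F2 to 2, taken as sodium 2-formyl-3,5-bis(methoxymethoxy)phenolate F3 (NaH, THF, 0 °C), would give racemic 2-{2-[5-bromo-2-methoxy-4-(methoxymethoxy)phenyl]-1-hydroxyprop-2-en-1-yl}-3,5-bis(methoxymethoxy)phenol F4. Warming F4 in toluene with a trace of PPTS should expel water, pass through quinone methide 10 and close to 11.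

Step 8. Addition of the bulky borane to the conjugated, trisubstituted alkene may be sluggish, since C4 lies beside the 5-OMOM group, and the temperature then required would erode facial selectivity. The fallback sets out from 11 and returns at 13; it replaces asymmetric induction by resolution. Hydroboration–oxidation with BH3·SMe2 (THF, 0 °C; NaOH, H2O2) would give the racemic trans-3-[5-bromo-2-methoxy-4-(methoxymethoxy)phenyl]-5,7-bis(methoxymethoxy)chroman-4-ol F5. Steglich esterification with (2S)-2-methoxy-2-phenylacetic acid (DCC, DMAP, CH2Cl2, 0 °C) would give the (3S,4R)-chroman-4-yl (2S)-2-methoxy-2-phenylacetate F6 together with the (3R,4S)-chroman-4-yl (2S)-2-methoxy-2-phenylacetate F7. These diastereomers are separated by chromatography or crystallisation and F7 is discarded. Saponification of F6 (LiOH, THF/MeOH/H2O) would return 13; at this stage C3 is not base-sensitive.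

Step 11. Acid-catalysed enolisation may partly erase C3, or the freed phenol may add to the prenyl alkene, while the least reactive MOM group (at O7, para to the carbonyl) is still being cleaved. The fallback sets out from 16 and returns at 17; it replaces protic hydrolysis by acetal-to-silyl exchange followed by buffered fluoride. Treatment of 16 with TESOTf and 2,2′-bipyridyl (CH2Cl2, 0 °C), a non-protic conversion known for aryl MOM ethers, would give (3S)-3-[2-methoxy-5-(3-methylbut-2-en-1-yl)-4-(triethylsilyloxy)phenyl]-5,7-bis(triethylsilyloxy)chroman-4-one F8. Desilylation with HF·pyridine buffered by excess pyridine (THF, 0 °C) would then give 17.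

Further compounds
F1 | step 7 | 1-bromo-5-(1-iodoethenyl)-4-methoxy-2-(methoxymethoxy)benzene | C=C(I)c1cc(Br)c(OCOC)cc1OC
F2 | step 7 | {1-[5-bromo-2-methoxy-4-(methoxymethoxy)phenyl]ethenyl}magnesium chloride | C=C([Mg]Cl)c1cc(Br)c(OCOC)cc1OC
F3 | step 7 | sodium 2-formyl-3,5-bis(methoxymethoxy)phenolate | O=Cc1c([O-])cc(OCOC)cc1OCOC.[Na+]
F4 | step 7 | 2-{2-[5-bromo-2-methoxy-4-(methoxymethoxy)phenyl]-1-hydroxyprop-2-en-1-yl}-3,5-bis(methoxymethoxy)phenol (racemic) | C=C(c1cc(Br)c(OCOC)cc1OC)C(O)c1c(O)cc(OCOC)cc1OCOC
F5 | step 8 | racemic trans-3-[5-bromo-2-methoxy-4-(methoxymethoxy)phenyl]-5,7-bis(methoxymethoxy)chroman-4-ol (both enantiomers) | COc1cc(OCOC)c(Br)cc1[C@H]1COc2cc(OCOC)cc(OCOC)c2[C@@H]1O.COc1cc(OCOC)c(Br)cc1[C@@H]1COc2cc(OCOC)cc(OCOC)c2[C@H]1O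
F6 | step 8 | (3S,4R)-3-[5-bromo-2-methoxy-4-(methoxymethoxy)phenyl]-5,7-bis(methoxymethoxy)chroman-4-yl (2S)-2-methoxy-2-phenylacetate | COc1cc(OCOC)c(Br)cc1[C@H]1COc2cc(OCOC)cc(OCOC)c2[C@@H]1OC(=O)[C@@H](OC)c1ccccc1
F7 | step 8 | (3R,4S)-3-[5-bromo-2-methoxy-4-(methoxymethoxy)phenyl]-5,7-bis(methoxymethoxy)chroman-4-yl (2S)-2-methoxy-2-phenylacetate | COc1cc(OCOC)c(Br)cc1[C@@H]1COc2cc(OCOC)cc(OCOC)c2[C@H]1OC(=O)[C@@H](OC)c1ccccc1
F8 | step 11 | (3S)-3-[2-methoxy-5-(3-methylbut-2-en-1-yl)-4-(triethylsilyloxy)phenyl]-5,7-bis(triethylsilyloxy)chroman-4-one | COc1cc(O[Si](CC)(CC)CC)c(CC=C(C)C)cc1[C@H]1COc2cc(O[Si](CC)(CC)CC)cc(O[Si](CC)(CC)CC)c2C1=O
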